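## Retrosynthetic overview

1. Atom labels: ring C1 (CH bearing the side chain), C2=C3 (butenolide alkene; C11H2–O on C2, C10=O on C3), C4/C5 (cyclopropane CH, C9 its CH2), C6 (CHMe), C7, C8 (CHOH); side chain C1′(H)(C12H2OAc)(homoprenyl).
2. Last ring: the butenolide, by Pd carbonylative lactonisation of a C3 vinyl triflate onto C11–OH; the primary acetate goes on last.
3. Key step (new): Au(I)-catalysed 1,2-acyloxy shift / intramolecular cyclopropanation of a tertiary propargylic acetate closes the eight-membered ring and the cyclopropane together (C4–C5, C4–C9) and leaves the C2=C3 enol acetate as triflate precursor.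
4. The cyclisation substrate is a cis-β,γ-disubstituted γ-lactone (C8–O–C12(=O)–C1′–C1). It serves as template, is then alkylated at C1′ (homoprenyl, trans) and reduced to the C8-OH/C12-OH diol.
5. The lactone comes from Fráter–Seebach alkylation (C1) of a Noyori β-hydroxy ester (C8) built on (S)-3-methylpent-4-enoic acid (C6). Ring order: γ-lactone → cyclooctene + cyclopropane (one step) → lactone opened → butenolide.

Assumption: the vinylcopper adds to 3 anti to the benzyl group of the chelated s-cis imide (1 is defined as the enantiomer that gives the 3S acyl unit); 5-iodo-2-methylpent-2-ene is bought or made from the commercial bromide with NaI.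

## Route

Step 1
Reactants: 1 4-benzyloxazolidin-2-one (the enantiomer that gives the drawn configuration in step 2); 2 (E)-but-2-enoyl chloride
Product: 3 4-benzyl-3-[(E)-but-2-enoyl]oxazolidin-2-one
Conditions: Et3N, LiCl, THF, 0 °C → rt
Reagents that add atoms: none
Why: LiCl/amine-mediated N-acylation of the oxazolidinone avoids strong base and polymerisation of the crotonyl unit; no stereocentre is touched.

Step 2
Reactants: 3 4-benzyl-3-[(E)-but-2-enoyl]oxazolidin-2-one
Product: 4 4-benzyl-3-[(3S)-3-methylpent-4-enoyl]oxazolidin-2-one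
Conditions: CH2=CHMgBr, CuBr·SMe2, THF/Me2S, −78 → −20 °C; NH4Cl (aq)
Reagents that add atoms: vinylmagnesium bromide, C=C[Mg]Br
Why: Auxiliary-controlled organocopper conjugate addition to the Mg-chelated s-cis enoyl imide, vinyl entering anti to the benzyl group, sets the future C6, as S with the chosen enantiomer of 1.

Step 3
Reactants: 4 4-benzyl-3-[(3S)-3-methylpent-4-enoyl]oxazolidin-2-one
Product: 5 (3S)-3-methylpent-4-enoic acid
Conditions: LiOH, H2O2, THF/H2O, 0 °C; Na2SO3; HCl
Reagents that add atoms: hydrogen peroxide, OO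
Why: Hydroperoxide attacks the exocyclic imide carbonyl selectively (standard auxiliary cleavage), freeing the acid and returning 1 without touching the β-stereocentre.

Step 4
Reactants: 5 (3S)-3-methylpent-4-enoic acid
Product: 7 tert-butyl (5S)-5-methyl-3-oxohept-6-enoate, via acyl imidazolide 6 (not isolated)
Conditions: CDI, THF, rt; then KO2CCH2CO2t-Bu, MgCl2, Et3N, MeCN, rt → 40 °C; 1 M HCl
Reagents that add atoms: potassium 3-(tert-butoxy)-3-oxopropanoate, CC(C)(C)OC(=O)CC(=O)[O-].[K+]
Why: Masamune–Brooks homologation, the magnesium malonate half-ester enolate being C-acylated by the acyl imidazolide and losing CO2, under conditions too mild to epimerise C6.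

Step 5
Reactants: 7 tert-butyl (5S)-5-methyl-3-oxohept-6-enoate
Product: 8 tert-butyl (3S,5S)-3-hydroxy-5-methylhept-6-enoate
Conditions: H2 (4 atm), RuCl2[(S)-BINAP] (0.5 mol %), MeOH, 50 °C
Reagents that add atoms: none
Why: Noyori asymmetric hydrogenation of the chelating β-keto ester, (S)-BINAP giving the 3S alcohol (future C8) under catalyst control while the unactivated terminal alkene is not reduced at low pressure.

Step 6
Reactants: 8 tert-butyl (3S,5S)-3-hydroxy-5-methylhept-6-enoate
Product: 10 di-tert-butyl (2S)-2-[(1S,3S)-1-hydroxy-3-methylpent-4-en-1-yl]butanedioate, via dilithium alkoxide enolate 9 (not isolated)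
Conditions: LDA (2.2 equiv), THF, −78 → −20 °C; BrCH2CO2t-Bu, DMPU, −78 → −20 °C
Reagents that add atoms: tert-butyl bromoacetate, CC(C)(C)OC(=O)CBr
Why: Fráter–Seebach alkylation, the lithium-chelated dianion being alkylated on the face away from the carbinol side chain, gives the anti (2S) product and so fixes C1 relative to C8.

Step 7
Reactants: 10 di-tert-butyl (2S)-2-[(1S,3S)-1-hydroxy-3-methylpent-4-en-1-yl]butanedioate
Product: 11 (2S,3S)-2-[(2S)-2-methylbut-3-en-1-yl]-5-oxooxolane-3-carboxylic acid (cis lactone acid)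
Conditions: TFA/CH2Cl2 1:3, 0 °C → rt
Reagents that add atoms: none
Why: Acidolysis of both tert-butyl esters and γ-lactonisation of the C8 hydroxyl onto the acetic acid arm (acyl substitution, retention at C8) give the cis-β,γ-disubstituted lactone; the β-lactone alternative is disfavoured.

Step 8
Reactants: 11 (2S,3S)-2-[(2S)-2-methylbut-3-en-1-yl]-5-oxooxolane-3-carboxylic acid
Product: 13 (4S,5S)-4-(2-diazoacetyl)-5-[(2S)-2-methylbut-3-en-1-yl]oxolan-2-one, via acid chloride 12 (not isolated)
Conditions: (COCl)2, DMF (cat.), CH2Cl2, 0 °C → rt; evaporate; CH2N2, Et2O, 0 °C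
Reagents that add atoms: diazomethane, C=[N+]=[N-]
Why: Acylation of diazomethane by the acid chloride (first stage of the Arndt–Eistert sequence) adds C11 without any base that could epimerise C1.

Step 9
Reactants: 13 (4S,5S)-4-(2-diazoacetyl)-5-[(2S)-2-methylbut-3-en-1-yl]oxolan-2-one
Product: 15 (4S,5S)-4-(2-hydroxyacetyl)-5-[(2S)-2-methylbut-3-en-1-yl]oxolan-2-one, via trifluoroacetate 14 (not isolated)
Conditions: TFA, CH2Cl2, 0 °C; then MeOH, NaHCO3 (aq), 0 °C
Reagents that add atoms: trifluoroacetic acid, OC(=O)C(F)(F)F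
Why: Acidolysis of the α-diazoketone (protonation, loss of N2, capture by trifluoroacetate) and mild methanolysis of the activated ester give the hydroxymethyl ketone.

Step 10
Reactants: 15 (4S,5S)-4-(2-hydroxyacetyl)-5-[(2S)-2-methylbut-3-en-1-yl]oxolan-2-one
Product: 16 (4S,5S)-4-{2-[(tert-butyldimethylsilyl)oxy]acetyl}-5-[(2S)-2-methylbut-3-en-1-yl]oxolan-2-one
Conditions: TBSCl, imidazole, DMF, 0 °C
Reagents that add atoms: tert-butyldimethylsilyl chloride, CC(C)(C)[Si](C)(C)Cl
Why: Silylation of the primary hydroxyl gives an oxygen at C11 that is a poor donor towards a gold carbenoid and a poor leaving group from the later enolate.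

Step 11
Reactants: 16 (4S,5S)-4-{2-[(tert-butyldimethylsilyl)oxy]acetyl}-5-[(2S)-2-methylbut-3-en-1-yl]oxolan-2-one
Product: 18 1-[(tert-butyldimethylsilyl)oxy]-2-{(2S,3S)-2-[(2S)-2-methylbut-3-en-1-yl]-5-oxooxolan-3-yl}but-3-yn-2-yl acetate (both C2 epimers), via bromomagnesium alkoxide 17 (not isolated)
Conditions: HC≡CMgBr, THF, −78 °C; then Ac2O, DMAP (cat.), −78 → 0 °C
Reagents that add atoms: ethynylmagnesium bromide, C#C[Mg]Br; acetic anhydride, CC(=O)OC(C)=O
Why: Chemoselective Grignard addition to the ketone (the lactone is inert at −78 °C) and in-flask acetylation of the tertiary alkoxide give the propargylic acetate; its new C2 centre need not be controlled because it becomes sp2 in step 12.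

Step 12
Reactants: 18 propargylic acetate (both C2 epimers)
Product: 19 tricyclic enol acetate (C1/C8 cis-fused γ-lactone on a bicyclo[6.1.0]non-2-ene; C2–CH2OTBS; C3–OAc; C9 anti to C6–CH3)
Conditions: Ph3PAuNTf2 (5 mol %), 4 Å MS, MeNO2, −20 °C → rt, 0.005 M (slow addition)
Reagents that add atoms: none
Why: Proposed new method: Au(I) π-activation of the terminal alkyne triggers 5-exo attack of the acetate carbonyl and a 1,2-acyloxy shift (Rautenstrauch type) that erases the C2 centre and gives the gold vinyl carbenoid Au=C4H–C3(OAc)=C2, whose geometrical isomers should interconvert through the reversible shift so that only the isomer with C1 cis to C4 is consumed, by [2+1] addition to the C5=C9 vinyl group held on the same face of the cis-lactone, closing the eight-membered ring and the cyclopropane (C4–C5, C4–C9) at once; the vinyl group should react in the conformer with C6–H eclipsing the alkene (methyl pseudo-equatorial), putting C9 anti to the C6 methyl, and the cis ring fusion then fixes C4 with C5; the closest known reaction type is the gold(I)-catalysed intramolecular cyclopropanation of secondary, arene-tethered propargylic esters to seven- and eight-membered rings, here extended to a tertiary, fully aliphatic, lactone-templated ester under substrate stereocontrol.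

Step 13
Reactants: 19 tricyclic enol acetate
Product: 21 tricyclic vinyl triflate (C3–OTf in place of C3–OAc), via potassium enolate 20 (not isolated)
Conditions: t-BuOK (1.05 equiv), THF, −78 °C; then Comins' reagent, −78 → −30 °C
Reagents that add atoms: Comins' reagent [N-(5-chloropyridin-2-yl)-bis(trifluoromethanesulfonyl)imide], FC(F)(F)S(=O)(=O)N(c1ccc(Cl)cn1)S(=O)(=O)C(F)(F)F
Why: tert-Butoxide removes the acetyl group of the enol ester to release the tetrasubstituted C2=C3 enolate regiospecifically, and O-sulfonylation by the triflimide traps it; the C11 silyloxy group is too poor a leaving group for E1cB at −78 °C.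

Step 14
Reactants: 21 tricyclic vinyl triflate
Product: 23 C1′-homoprenyl lactone (4-methylpent-3-enyl group on the lactone α-carbon; trans to the C1–C2 bond), via lithium lactone enolate 22 (not isolated)
Conditions: LDA (1.1 equiv), THF, −78 °C; then 5-iodo-2-methylpent-2-ene, DMPU, −78 → −30 °C
Reagents that add atoms: 5-iodo-2-methylpent-2-ene, CC(C)=CCCI
Why: Enolate alkylation of the γ-lactone on its convex face, anti to the C1–C2 bond of the cis-fused ring, sets C1′ (S in the target) trans to C1.

Step 15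
Reactants: 23 C1′-homoprenyl lactone
Product: 24 diol (C8–OH and C12–OH; C11–OTBS; C3–OTf)
Conditions: LiBH4, MeOH (1 equiv), THF, 0 °C → rt
Reagents that add atoms: none
Why: Hydride reduction of the lactone to the 1,4-diol leaves the vinyl triflate, silyl ether, cyclopropane and alkene untouched and affects no stereocentre.

Step 16
Reactants: 24 diol
Product: 25 triol vinyl triflate (C8–OH; C11–OH; C12–OH; C3–OTf)
Conditions: HF·pyridine, pyridine, THF, 0 °C → rt
Reagents that add atoms: none
Why: Fluoride cleavage of the primary allylic silyl ether under buffered acidic conditions that do not attack the triflate.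

Step 17
Reactants: 25 triol vinyl triflate
Product: 26 butenolide diol (deacetyl target)
Conditions: Pd(PPh3)4 (10 mol %), CO (1 atm), Et3N, LiCl, MeCN, 60 °C
Reagents that add atoms: carbon monoxide, [C-]#[O+]
Why: Carbonylative lactonisation (oxidative addition of the vinyl triflate, CO insertion, capture of the acyl–palladium by the cis C11–OH) closes the butenolide; C8–OH and C12–OH lie trans across C2=C3 and cannot lactonise.

Step 18
Reactants: 26 butenolide diol
Product: 27 target CNP0267808.2
Conditions: AcCl (1.05 equiv), 2,4,6-collidine, CH2Cl2, −78 °C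
Reagents that add atoms: acetyl chloride, CC(=O)Cl
Why: Kinetically selective acylation of the unhindered primary C12–OH over the hindered secondary C8–OH.

## Compound list

1 | 4-benzyloxazolidin-2-one (one enantiomer; the SMILES of 1, 3 and 4 omit its configuration) | O=C1NC(Cc2ccccc2)CO1 | starting material
2 | (E)-but-2-enoyl chloride | C/C=C/C(=O)Cl | starting material
3 | 4-benzyl-3-[(E)-but-2-enoyl]oxazolidin-2-one | C/C=C/C(=O)N1C(Cc2ccccc2)COC1=O | intermediate
4 | 4-benzyl-3-[(3S)-3-methylpent-4-enoyl]oxazolidin-2-one | C=C[C@@H](C)CC(=O)N1C(Cc2ccccc2)COC1=O | intermediate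
5 | (3S)-3-methylpent-4-enoic acid | C=C[C@@H](C)CC(=O)O | intermediate
6 | (3S)-1-(imidazol-1-yl)-3-methylpent-4-en-1-one (acyl imidazolide; not isolated) | C=C[C@@H](C)CC(=O)n1ccnc1 | intermediate
7 | tert-butyl (5S)-5-methyl-3-oxohept-6-enoate | C=C[C@@H](C)CC(=O)CC(=O)OC(C)(C)C | intermediate
8 | tert-butyl (3S,5S)-3-hydroxy-5-methylhept-6-enoate | C=C[C@@H](C)C[C@H](O)CC(=O)OC(C)(C)C | intermediate
9 | dilithium alkoxide enolate of 8 (not isolated) | [Li+].[Li+].C=C[C@@H](C)C[C@H]([O-])C=C([O-])OC(C)(C)C | intermediate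
10 | di-tert-butyl (2S)-2-[(1S,3S)-1-hydroxy-3-methylpent-4-en-1-yl]butanedioate | CC(C)(C)OC(=O)C[C@@H]([C@@H](O)C[C@H](C)C=C)C(=O)OC(C)(C)C | intermediate
11 | (2S,3S)-2-[(2S)-2-methylbut-3-en-1-yl]-5-oxooxolane-3-carboxylic acid (cis lactone acid) | OC(=O)[C@H]1CC(=O)O[C@H]1C[C@H](C)C=C | intermediate
12 | acid chloride of 11 (not isolated) | ClC(=O)[C@H]1CC(=O)O[C@H]1C[C@H](C)C=C | intermediate
13 | (4S,5S)-4-(2-diazoacetyl)-5-[(2S)-2-methylbut-3-en-1-yl]oxolan-2-one | [N-]=[N+]=CC(=O)[C@H]1CC(=O)O[C@H]1C[C@H](C)C=C | intermediate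
14 | 2-oxo-2-{(2S,3S)-2-[(2S)-2-methylbut-3-en-1-yl]-5-oxooxolan-3-yl}ethyl trifluoroacetate (not isolated) | O=C(OCC(=O)[C@H]1CC(=O)O[C@H]1C[C@H](C)C=C)C(F)(F)F | intermediate
15 | (4S,5S)-4-(2-hydroxyacetyl)-5-[(2S)-2-methylbut-3-en-1-yl]oxolan-2-one | OCC(=O)[C@H]1CC(=O)O[C@H]1C[C@H](C)C=C | intermediate
16 | (4S,5S)-4-{2-[(tert-butyldimethylsilyl)oxy]acetyl}-5-[(2S)-2-methylbut-3-en-1-yl]oxolan-2-one | CC(C)(C)[Si](C)(C)OCC(=O)[C@H]1CC(=O)O[C@H]1C[C@H](C)C=C | intermediate
17 | bromomagnesium alkoxide of the ethynyl carbinol from 16 (not isolated; both C2 epimers) | CC(C)(C)[Si](C)(C)OCC(O[Mg]Br)(C#C)[C@H]1CC(=O)O[C@H]1C[C@H](C)C=C | intermediate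
18 | 1-[(tert-butyldimethylsilyl)oxy]-2-{(2S,3S)-2-[(2S)-2-methylbut-3-en-1-yl]-5-oxooxolan-3-yl}but-3-yn-2-yl acetate (both C2 epimers) | CC(=O)OC(CO[Si](C)(C)C(C)(C)C)(C#C)[C@H]1CC(=O)O[C@H]1C[C@H](C)C=C | intermediate
19 | tricyclic enol acetate: bicyclo[6.1.0]non-2-ene (C1–C8, bridge C9) with cis-fused γ-lactone across C1/C8, C2–CH2OTBS, C3–OAc, C6–CH3; C9 anti to C6–CH3; C1, C4, C5, C6, C8 arranged as in the target | O=C1C[C@@H]2C(CO[Si](C)(C)C(C)(C)C)=C(OC(C)=O)[C@@H]3C[C@@H]3[C@@H](C)C[C@@H]2O1 | intermediate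
20 | potassium C2=C3 enolate from 19 (not isolated) | [K+].O=C1C[C@@H]2C(CO[Si](C)(C)C(C)(C)C)=C([O-])[C@@H]3C[C@@H]3[C@@H](C)C[C@@H]2O1 | intermediate
21 | tricyclic vinyl triflate: as 19 with C3–OSO2CF3 | O=C1C[C@@H]2C(CO[Si](C)(C)C(C)(C)C)=C(OS(=O)(=O)C(F)(F)F)[C@@H]3C[C@@H]3[C@@H](C)C[C@@H]2O1 | intermediate
22 | lithium enolate of the γ-lactone of 21 (not isolated) | [Li+].[O-]C1=C[C@@H]2C(CO[Si](C)(C)C(C)(C)C)=C(OS(=O)(=O)C(F)(F)F)[C@@H]3C[C@@H]3[C@@H](C)C[C@@H]2O1 | intermediate
23 | C1′-homoprenyl lactone: as 21 with a 4-methylpent-3-enyl group on the lactone α-carbon C1′, trans to the C1–C2 bond | O=C1[C@@H](CCC=C(C)C)[C@@H]2C(CO[Si](C)(C)C(C)(C)C)=C(OS(=O)(=O)C(F)(F)F)[C@@H]3C[C@@H]3[C@@H](C)C[C@@H]2O1 | intermediate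
24 | diol: lactone of 23 reduced to C8–OH and C12H2–OH; C11–OTBS and C3–OTf retained | OC[C@@H](CCC=C(C)C)[C@@H]1C(CO[Si](C)(C)C(C)(C)C)=C(OS(=O)(=O)C(F)(F)F)[C@@H]2C[C@@H]2[C@@H](C)C[C@@H]1O | intermediate
25 | triol vinyl triflate: as 24 with free C11H2–OH | OC[C@@H](CCC=C(C)C)[C@@H]1C(CO)=C(OS(=O)(=O)C(F)(F)F)[C@@H]2C[C@@H]2[C@@H](C)C[C@@H]1O | intermediate
26 | butenolide diol (deacetyl target): butenolide fused at C2=C3, free C8–OH and C12–OH | OC[C@@H](CCC=C(C)C)[C@@H]1C2=C(C(=O)OC2)[C@@H]2C[C@@H]2[C@@H](C)C[C@@H]1O | intermediate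
27 | CNP0267808.2: C12 acetate of 26 (C1′ S, C1 R, C4 R, C5 R, C6 S, C8 S) | CC(=O)OC[C@@H](CCC=C(C)C)[C@@H]1C2=C(C(=O)OC2)[C@@H]2C[C@@H]2[C@@H](C)C[C@@H]1O | target

## Step count and weak points

Total step count: 18. Longest linear sequence: 18 (the route is fully linear from 1 and 2).

**Step 12 (the proposed Au step).** It may fail through slow eight-ring closure, diversion of the carbenoid isomer that has C11 cis to C4, or an insufficient facial preference at the vinyl group. The fallback uses known chemistry only; it sets out from 16 and comes back at 21. Wittig methoxymethylenation of 16 (Ph3P=CHOMe, THF, −78 → 0 °C) gives the methyl enol ether F1. Brief hydrolysis with aqueous oxalic acid in THF gives the one-carbon-homologated aldehyde F2, in which C3 is the formyl carbon on C2–H. Vinylmagnesium bromide at −78 °C gives the allylic alcohol F3. Ring-closing metathesis (Grubbs second-generation catalyst, CH2Cl2, 40 °C, 2 mM) on the cis-lactone template closes the eight-membered ring as the Z-cyclooctenol F4 (C4=C5). Dess–Martin oxidation gives the cis-enone F5. Corey–Chaykovsky cyclopropanation (Me3S(O)I, NaH, DMSO) gives the cyclopropyl ketone F6, the ylide adding to C5 anti to the C6 methyl. KHMDS and Comins' reagent (enolisation is possible only towards C2) then give 21.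

**Step 14 (lactone alkylation with an unactivated homoallylic iodide).** E2 loss of HI from the iodide and slow alkylation can erode the yield. The fallback sets out from 21 and comes back at 23. The lithium enolate is alkylated with allyl bromide (fast, same convex-face selectivity) to give the α-allyl lactone F7. 9-BBN followed by NaBO3 oxidises the only terminal alkene to the primary alcohol F8. Dess–Martin oxidation gives the aldehyde F9. Wittig reaction with isopropylidenetriphenylphosphorane (THF, −78 °C) installs the trisubstituted alkene and gives 23.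

**Step 11 (one-flask ethynylation and acetylation).** The tertiary alkoxide sits 1,4 to the lactone carbonyl and could translactonise, and the ketone is epimerisable at C1. The fallback sets out from 16 and comes back at 18. It separates C–C from C–O bond formation so that no alkoxide is left standing. The non-basic ethynylcerium reagent (HC≡CMgBr, CeCl3, THF, −78 °C) is added and quenched cold with acetic acid, and the free tertiary propargylic alcohol F10 is isolated. The neutral alcohol is then acetylated by nucleophilic catalysis (Ac2O, Et3N, DMAP, CH2Cl2, 35 °C) to give 18.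

## Further compounds

F1 | step 12 | methyl enol ether from 16 (C2=CH–OCH3; E/Z mixture) | COC=C(CO[Si](C)(C)C(C)(C)C)[C@H]1CC(=O)O[C@H]1C[C@H](C)C=C
F2 | step 12 | homologated aldehyde (C2H bearing CHO = C3, CH2OTBS and the lactone; C2 epimers) | O=CC(CO[Si](C)(C)C(C)(C)C)[C@H]1CC(=O)O[C@H]1C[C@H](C)C=C
F3 | step 12 | allylic alcohol (C3H(OH)–C4H=CH2; epimers at C2 and C3) | C=CC(O)C(CO[Si](C)(C)C(C)(C)C)[C@H]1CC(=O)O[C@H]1C[C@H](C)C=C
F4 | step 12 | Z-cyclooctenol cis-fused to the γ-lactone (C3–OH, C4=C5) | O=C1C[C@@H]2C(CO[Si](C)(C)C(C)(C)C)C(O)/C=C\[C@@H](C)C[C@@H]2O1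
F5 | step 12 | cis-cyclooctenone (C3=O, C4=C5) | O=C1C[C@@H]2C(CO[Si](C)(C)C(C)(C)C)C(=O)/C=C\[C@@H](C)C[C@@H]2O1
F6 | step 12 | cyclopropyl ketone (C3=O; cyclopropane C4/C5/C9 anti to C6–CH3; C2 epimers) | O=C1C[C@@H]2C(CO[Si](C)(C)C(C)(C)C)C(=O)[C@@H]3C[C@@H]3[C@@H](C)C[C@@H]2O1
F7 | step 14 | α-allyl lactone (allyl on C1′, trans to the C1–C2 bond) | O=C1[C@@H](CC=C)[C@@H]2C(CO[Si](C)(C)C(C)(C)C)=C(OS(=O)(=O)C(F)(F)F)[C@@H]3C[C@@H]3[C@@H](C)C[C@@H]2O1
F8 | step 14 | primary alcohol (3-hydroxypropyl on C1′) | O=C1[C@@H](CCCO)[C@@H]2C(CO[Si](C)(C)C(C)(C)C)=C(OS(=O)(=O)C(F)(F)F)[C@@H]3C[C@@H]3[C@@H](C)C[C@@H]2O1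
F9 | step 14 | aldehyde (3-oxopropyl on C1′) | O=C1[C@@H](CCC=O)[C@@H]2C(CO[Si](C)(C)C(C)(C)C)=C(OS(=O)(=O)C(F)(F)F)[C@@H]3C[C@@H]3[C@@H](C)C[C@@H]2O1
F10 | step 11 | free tertiary propargylic alcohol (both C2 epimers) | CC(C)(C)[Si](C)(C)OCC(O)(C#C)[C@H]1CC(=O)O[C@H]1C[C@H](C)C=C
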